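**Plan**

- Retrosynthesis cuts the O–CH3 bond of ring A first (with a temporary MOM ether on the ring B hydroxyl), then the diaryl ether bond between the bridging oxygen and ring A.
- The second cut is open because ring B, a C6Br4 ring with oxygen on two adjacent carbons, is a mono-arylated tetrabromocatechol, the reduced form of tetrabromo-o-benzoquinone, and ring A is a 2,4-dibromophenol whose single free ortho/para carbon (C6) is the one bonded to the bridging oxygen.
- Forward, both benzene rings are bought intact. 2,4-Dibromophenol and o-bromanil are joined by a redox-neutral radical-pair O–C6 coupling (no ring is formed), the ring B hydroxyl is masked through the monoanion, the ring A hydroxyl is methylated, and the mask is removed.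
- The target has no stereocentre; the only sp3 carbon on the way, C6 of a transient dienone, is lost on tautomerization.

Key step: step 1

Assumption: the ring B hydroxyl of the coupled bisphenol is taken to be the more acidic of the two, because it has two additional bromine atoms meta to it; the masking step rests on this.

**Route**

Step 1
Reactants: 1 2,4-dibromophenol; 2 tetrabromo-1,2-benzoquinone (o-bromanil)
Product: 6 2,3,4,5-tetrabromo-6-(3,5-dibromo-2-hydroxyphenoxy)phenol, via 2,4-dibromophenoxyl radical 3 (not isolated), via tetrabromosemiquinone radical 4 (not isolated), via cyclohexadienone tautomer 5 (not isolated)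
Conditions: 1 (2 equiv), 2 (1 equiv), PhCl, 90 °C, Ar, dark
Reagents that add atoms: none
Why: Proposed new method: o-bromanil 2 is expected to take the phenolic hydrogen of 1 by proton-coupled electron transfer (uphill but reversible), giving phenoxyl radical 3 and semiquinone radical 4 in one solvent cage; the oxygen radical of 4 then bonds to C6 of 3, a site of high spin density, and the dienone 5 so formed enolizes to 6, a redox-neutral addition that keeps every atom of 1 and 2. The closest known reaction types are dehydrogenative couplings with high-potential quinones (DDQ, o-chloranil), in which the quinone abstracts hydrogen and its reduced form ends up O-bonded to the substrate, and the enzymatic phenoxyl-radical C–O coupling of bromophenols. No ring is closed and no stereocentre survives, the sp3 carbon of 5 being lost on tautomerization. The step needs cross-coupling over homodimerization of 3, and C6 over C2 and C4: in-cage collapse of the unlike pair in a non-polar solvent should favour the former, and the bromine atoms at C2 and C4 secure the latter, since attack there gives bromodienones that cannot aromatize by tautomerization and can revert. Product 6 has no free ortho or para carbon on ring A and should not be arylated again, the excess of 1 keeps 2 from oxidizing 6 further, and no metal or external oxidant is present to touch the six C–Br bonds.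

Step 2
Reactants: 6 2,3,4,5-tetrabromo-6-(3,5-dibromo-2-hydroxyphenoxy)phenol
Product: 7 2,4-dibromo-6-[2,3,4,5-tetrabromo-6-(methoxymethoxy)phenoxy]phenol
Conditions: NaH (1.0 equiv), DMF, 0 °C; then MOMCl (1.0 equiv), 0 °C to rt
Reagents that add atoms: chloromethyl methyl ether (MOMCl), COCCl
Why: One equivalent of base places the single negative charge on the more acidic ring B oxygen, and the fast, weakly discriminating Williamson-type O-alkylation by MOMCl should follow that anion population while the ring A hydroxyl stays protonated.

Step 3
Reactants: 7 2,4-dibromo-6-[2,3,4,5-tetrabromo-6-(methoxymethoxy)phenoxy]phenol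
Product: 8 1,2,3,4-tetrabromo-5-(3,5-dibromo-2-methoxyphenoxy)-6-(methoxymethoxy)benzene
Conditions: MeI, K2CO3, acetone, 40 °C
Reagents that add atoms: iodomethane, CI
Why: Williamson ether synthesis on the only remaining phenol, whose di-ortho-substituted phenoxide is still open to the small electrophile MeI, under basic conditions to which the MOM acetal, the diaryl ether and the six C–Br bonds are inert.

Step 4
Reactants: 8 1,2,3,4-tetrabromo-5-(3,5-dibromo-2-methoxyphenoxy)-6-(methoxymethoxy)benzene
Product: 9 2,3,4,5-tetrabromo-6-(3,5-dibromo-2-methoxyphenoxy)phenol (CNP0187182.0)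
Conditions: HCl (3 M in MeOH), THF, 40 °C
Reagents that add atoms: none
Why: Acid-catalysed cleavage of the MOM acetal (transacetalization to methanol) frees the ring B phenol, while the aryl methyl ether, the diaryl ether and the C–Br bonds do not react with dilute HCl.

**Compound list**

1 | 2,4-dibromophenol | Oc1ccc(Br)cc1Br | starting material
2 | tetrabromo-1,2-benzoquinone (o-bromanil) | O=C1C(=O)C(Br)=C(Br)C(Br)=C1Br | starting material
3 | 2,4-dibromophenoxyl radical | [O]c1ccc(Br)cc1Br | intermediate
4 | 2,3,4,5-tetrabromo-6-hydroxyphenoxyl radical (neutral tetrabromo-o-semiquinone) | Oc1c([O])c(Br)c(Br)c(Br)c1Br | intermediate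
5 | 2,4-dibromo-6-(2,3,4,5-tetrabromo-6-hydroxyphenoxy)cyclohexa-2,4-dien-1-one (racemic at C6) | O=C1C(Br)=CC(Br)=CC1Oc1c(O)c(Br)c(Br)c(Br)c1Br | intermediate
6 | 2,3,4,5-tetrabromo-6-(3,5-dibromo-2-hydroxyphenoxy)phenol | Oc1c(Br)cc(Br)cc1Oc1c(O)c(Br)c(Br)c(Br)c1Br | intermediate
7 | 2,4-dibromo-6-[2,3,4,5-tetrabromo-6-(methoxymethoxy)phenoxy]phenol | Oc1c(Br)cc(Br)cc1Oc1c(OCOC)c(Br)c(Br)c(Br)c1Br | intermediate
8 | 1,2,3,4-tetrabromo-5-(3,5-dibromo-2-methoxyphenoxy)-6-(methoxymethoxy)benzene | COc1c(Br)cc(Br)cc1Oc1c(OCOC)c(Br)c(Br)c(Br)c1Br | intermediate
9 | 2,3,4,5-tetrabromo-6-(3,5-dibromo-2-methoxyphenoxy)phenol | COc1c(Br)cc(Br)cc1Oc1c(O)c(Br)c(Br)c(Br)c1Br | target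

**Step count**

Total steps: 4. Longest linear sequence: 4 steps (from 1 and 2 to 9).

**Steps most likely to fail**

Step 1 (proposed new method). The radicals may leave the cage, so that the phenoxyl radical homodimerizes and the semiquinone disproportionates. The phenol may instead displace a ring bromine of the quinone by addition–elimination. The first hydrogen transfer may be too slow at a temperature the quinone tolerates. The product may be oxidized further with loss of bromine to a dibenzodioxin.

The fallback makes the ether bond by the known metal-free O-arylation of a phenol with a diaryliodonium salt. Setting out from 1, iodination ortho to the hydroxyl (NIS, cat. TsOH, MeCN) would give 2,4-dibromo-6-iodophenol F1. Methylation (MeI, K2CO3, acetone) would give 1,5-dibromo-3-iodo-2-methoxybenzene F2. One-pot oxidation to trivalent iodine and arylation (mCPBA, TsOH·H2O, MeCN, then 1,3,5-trimethoxybenzene) would give (3,5-dibromo-2-methoxyphenyl)(2,4,6-trimethoxyphenyl)iodonium tosylate F3. Setting out from 2, reduction with Na2S2O4 (EtOAc/H2O) would give tetrabromocatechol F4. The monopotassium salt of F4 (KOt-Bu, THF, catechol in excess to hold back double arylation) should be arylated by F3 with transfer of the electron-poorer, ortho-substituted aryl group, the trimethoxyphenyl group leaving with the iodine. This gives 9 directly, so the detour comes back to the route at 9 and steps 2 to 4 fall away.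

Step 2. The alkylation may fail to discriminate the two hydroxyls, through reaction of the minor but more nucleophilic ring A phenoxide or through bis-alkylation after proton exchange.

The fallback rests the differentiation on ester leaving-group ability and sets out from 6. Ac2O/pyridine would give 2-(2-acetoxy-3,5-dibromophenoxy)-3,4,5,6-tetrabromophenyl acetate F5. One equivalent of pyrrolidine (THF, 0 °C) should cleave the more activated ester, that of the tetrabromophenol, to give 2,4-dibromo-6-(2,3,4,5-tetrabromo-6-hydroxyphenoxy)phenyl acetate F6; an acetyl group that migrates would also settle on the less acidic ring A oxygen, so kinetic and thermodynamic preference point the same way. MOMCl/i-Pr2NEt (CH2Cl2) would then mask the free ring B hydroxyl as 2,4-dibromo-6-[2,3,4,5-tetrabromo-6-(methoxymethoxy)phenoxy]phenyl acetate F7. K2CO3/MeOH would remove the acetate, and the detour comes back to the route at 7.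

Step 3. The methoxymethyl group may transfer from the ring B oxygen to the ring A phenoxide under base, scrambling the two oxygens, and the alkylation of the di-ortho-substituted phenoxide may be slow.

The fallback sets out from 7 and forms the methyl ether without a free phenoxide, by Mitsunobu etherification with methanol (MeOH, PPh3, DIAD, THF, 0 °C to rt), in which the acidic phenol is the pronucleophile and the activated methanol the electrophile. It comes back to the route at 8. New compounds on this detour: none F0.

**Further compounds**

F1 | step 1 | 2,4-dibromo-6-iodophenol | Oc1c(Br)cc(Br)cc1I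
F2 | step 1 | 1,5-dibromo-3-iodo-2-methoxybenzene | COc1c(Br)cc(Br)cc1I
F3 | step 1 | (3,5-dibromo-2-methoxyphenyl)(2,4,6-trimethoxyphenyl)iodonium tosylate | COc1cc(OC)c([I+]c2cc(Br)cc(Br)c2OC)c(OC)c1.Cc1ccc(cc1)S(=O)(=O)[O-]
F4 | step 1 | 3,4,5,6-tetrabromobenzene-1,2-diol (tetrabromocatechol) | Oc1c(O)c(Br)c(Br)c(Br)c1Br
F5 | step 2 | 2-(2-acetoxy-3,5-dibromophenoxy)-3,4,5,6-tetrabromophenyl acetate | CC(=O)Oc1c(Br)cc(Br)cc1Oc1c(OC(C)=O)c(Br)c(Br)c(Br)c1Br
F6 | step 2 | 2,4-dibromo-6-(2,3,4,5-tetrabromo-6-hydroxyphenoxy)phenyl acetate | CC(=O)Oc1c(Br)cc(Br)cc1Oc1c(O)c(Br)c(Br)c(Br)c1Br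
F7 | step 2 | 2,4-dibromo-6-[2,3,4,5-tetrabromo-6-(methoxymethoxy)phenoxy]phenyl acetate | CC(=O)Oc1c(Br)cc(Br)cc1Oc1c(OCOC)c(Br)c(Br)c(Br)c1Br
F0 | step 3 | none | none
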